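**Plan**

The target is 5,8-dihydroxy-7-methoxy-6-(3-methylbut-2-enyl)-3-(2,4,5-trimethoxyphenyl)chromen-4-one.
- Retrosynthesis cuts, on ring A, the side-chain alkene (prenyl back to allyl), the C8–O bond and the C6–allyl bond; then C4–C4a, O1–C2 and C2–C3 of ring C.
- Forward: rings A and B are bought intact. The three-carbon bridge is built on the ring B arylacetate (formylation), joined to 3,5-dimethoxyphenol through oxygen, and ring C is closed by acylation at C4a; it is the only ring formed.
- The closure is possible because C4 is bonded to C4a, a ring A carbon ortho to O1 and ortho/para to the C5 and C7 oxygens, and because the two ortho carbons of the symmetric phenoxy ring are equivalent.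
- Ring A is then completed: chelation-guided 5-O-demethylation, O-allylation and Claisen shift to C6, Elbs hydroxylation at C8, cross-metathesis of allyl to prenyl.
- The target has no stereocentre and its side-chain alkene carries two identical methyl groups, so nothing stereochemical has to be set; the acrylate geometry matters only for ring closure.

Key step: step 5

Assumption: hydroxymethylene ester 3 is written as its hydrogen-bonded (Z)-enol, which stands for the formyl ester tautomer as well.

**Route**

Step 1
Reactants: 1 methyl (2,4,5-trimethoxyphenyl)acetate; 2 methyl formate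
Product: 3 methyl (Z)-3-hydroxy-2-(2,4,5-trimethoxyphenyl)prop-2-enoate
Conditions: NaH, HCO2Me (excess), THF, 0 °C to rt; then 1 M HCl
Reagents that add atoms: none
Why: Crossed Claisen condensation, in which the ester enolate of 1 is formylated by the non-enolisable methyl formate and the product is drained as its stabilised sodium enolate, the standard entry to 2-aryl-3-hydroxyacrylates.

Step 2
Reactants: 3 methyl (Z)-3-hydroxy-2-(2,4,5-trimethoxyphenyl)prop-2-enoate
Product: 4 methyl (Z)-3-(4-methylphenylsulfonyloxy)-2-(2,4,5-trimethoxyphenyl)prop-2-enoate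
Conditions: TsCl, TMEDA, LiCl, MeCN, 0 °C
Reagents that add atoms: p-toluenesulfonyl chloride, Cc1ccc(cc1)S(Cl)(=O)=O
Why: Enol tosylate formation by O-sulfonylation, in which the lithium chelate between the enolate oxygen and the ester carbonyl holds these groups cis, so the (Z)-tosylate should result.

Step 3
Reactants: 4 methyl (Z)-3-(4-methylphenylsulfonyloxy)-2-(2,4,5-trimethoxyphenyl)prop-2-enoate; 5 3,5-dimethoxyphenol
Product: 6 methyl (Z)-3-(3,5-dimethoxyphenoxy)-2-(2,4,5-trimethoxyphenyl)prop-2-enoate
Conditions: K2CO3, DMF, rt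
Reagents that add atoms: none
Why: Nucleophilic vinylic substitution by addition–elimination, in which the phenoxide adds to the β-carbon of the acrylate and tosylate leaves from the ester-stabilised carbanion, normally with retention, so the (Z)-aryl vinyl ether is expected; any (E)-isomer can be carried on because the acid medium of step 5 interconverts the two.

Step 4
Reactants: 6 methyl (Z)-3-(3,5-dimethoxyphenoxy)-2-(2,4,5-trimethoxyphenyl)prop-2-enoate
Product: 7 (Z)-3-(3,5-dimethoxyphenoxy)-2-(2,4,5-trimethoxyphenyl)prop-2-enoic acid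
Conditions: LiOH, THF/MeOH/H2O, rt; then 1 M HCl, 0 °C
Reagents that add atoms: lithium hydroxide, [Li+].[OH-]
Why: Saponification at the ester carbonyl, which should be preferred because the β-aryloxy donor makes the β-carbon a poor Michael acceptor, as in the routine hydrolysis of 3-aryloxyacrylates.

Step 5
Reactants: 7 (Z)-3-(3,5-dimethoxyphenoxy)-2-(2,4,5-trimethoxyphenyl)prop-2-enoic acid
Product: 9 5,7-dimethoxy-3-(2,4,5-trimethoxyphenyl)chromen-4-one, via trifluoroacetic mixed anhydride 8 (not isolated)
Conditions: (CF3CO)2O (2 equiv), CH2Cl2, 0 °C to rt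
Reagents that add atoms: none
Why: Intramolecular Friedel–Crafts acylation of a β-aryloxyacrylic acid, the known acid-mediated route from such acids to chromones: (CF3CO)2O converts 7 into mixed anhydride 8, whose acyl carbon (as the anhydride or the acylium ion it ionises to) is attacked by the phenoxy carbon ortho to the vinyl ether oxygen, and proton loss restores the arene. Ring C closes in a 6-exo mode (6-exo-trig on the anhydride carbonyl) through a six-membered transition state, forming C4–C4a, and no stereocentre is created. The attacked carbon is ortho to one methoxy group, para to the other and ortho to the ether oxygen, so the mild mixed anhydride should suffice and ring closure should outrun trifluoroacetylation of either arene. Site selectivity is secured by the mirror symmetry of the 3,5-dimethoxyphenoxy ring, whose two ortho carbons are equivalent, and ring B cannot compete because acylation there would give a four-membered ring. The closure needs the aryloxy group cis to the acyl group; the (Z)-geometry of 7 provides this, and the CF3CO2H set free can equilibrate the push–pull alkene by reversible C-protonation if any (E)-isomer is present.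

Step 6
Reactants: 9 5,7-dimethoxy-3-(2,4,5-trimethoxyphenyl)chromen-4-one
Product: 11 5-hydroxy-7-methoxy-3-(2,4,5-trimethoxyphenyl)chromen-4-one, via dichloroboron chelate 10 (not isolated)
Conditions: BCl3, CH2Cl2, −78 to 0 °C; then H2O
Reagents that add atoms: none
Why: Chelation-directed Lewis acid ether cleavage, in which BCl3 binds the C4 carbonyl and the peri 5-methoxy oxygen in a six-membered chelate, so chloride should demethylate only that ether and leave the other four methoxy groups.

Step 7
Reactants: 11 5-hydroxy-7-methoxy-3-(2,4,5-trimethoxyphenyl)chromen-4-one; 12 allyl bromide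
Product: 13 7-methoxy-5-(prop-2-enyloxy)-3-(2,4,5-trimethoxyphenyl)chromen-4-one
Conditions: K2CO3, DMF, 60 °C
Reagents that add atoms: none
Why: Williamson ether synthesis, in which the hydrogen-bonded 5-OH is the only acidic site and is alkylated by the reactive allylic bromide in warm DMF.

Step 8
Reactants: 13 7-methoxy-5-(prop-2-enyloxy)-3-(2,4,5-trimethoxyphenyl)chromen-4-one
Product: 15 5-hydroxy-7-methoxy-6-(prop-2-enyl)-3-(2,4,5-trimethoxyphenyl)chromen-4-one, via C6 dienone 14 (not isolated)
Conditions: PhNEt2, 200 °C
Reagents that add atoms: none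
Why: Aromatic Claisen rearrangement ([3,3]-sigmatropic shift), in which only C6 of the two positions ortho to the C5 ether carries hydrogen (C4a is the ring fusion), so the allyl group should arrive at C6 and dienone 14 should tautomerise to the chelated phenol.

Step 9
Reactants: 15 5-hydroxy-7-methoxy-6-(prop-2-enyl)-3-(2,4,5-trimethoxyphenyl)chromen-4-one
Product: 17 5,8-dihydroxy-7-methoxy-6-(prop-2-enyl)-3-(2,4,5-trimethoxyphenyl)chromen-4-one, via potassium C8 sulfate 16 (not isolated)
Conditions: K2S2O8, aq. KOH, pyridine, 0 to 20 °C; then aq. HCl, a little Na2SO3, 80 °C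
Reagents that add atoms: potassium peroxodisulfate, [K+].[K+].[O-]S(=O)(=O)OOS(=O)(=O)[O-]
Why: Elbs persulfate oxidation, in which the C5 phenolate attacks peroxodisulfate through its para carbon C8, the only unsubstituted ring A position, and warm dilute acid hydrolyses aryl sulfate 16 to the hydroquinone, as established for 5-hydroxychromones and 5-hydroxyflavones.

Step 10
Reactants: 17 5,8-dihydroxy-7-methoxy-6-(prop-2-enyl)-3-(2,4,5-trimethoxyphenyl)chromen-4-one; 18 2-methylbut-2-ene
Product: 19 5,8-dihydroxy-7-methoxy-6-(3-methylbut-2-enyl)-3-(2,4,5-trimethoxyphenyl)chromen-4-one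
Conditions: second-generation Grubbs catalyst (H2IMes)(PCy3)Cl2Ru=CHPh (5 mol %), 2-methylbut-2-ene (excess), CH2Cl2, 40 °C, argon
Reagents that add atoms: none
Why: Olefin cross-metathesis of the terminal allyl group with excess 2-methylbut-2-ene, the usual conversion of aryl-allyl into aryl-prenyl, which tolerates free phenols and releases propene.

**Compound list**

1 | methyl (2,4,5-trimethoxyphenyl)acetate | COC(=O)Cc1cc(OC)c(OC)cc1OC | starting material
2 | methyl formate | COC=O | starting material
3 | methyl (Z)-3-hydroxy-2-(2,4,5-trimethoxyphenyl)prop-2-enoate | COC(=O)/C(=C\O)c1cc(OC)c(OC)cc1OC | intermediate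
4 | methyl (Z)-3-(4-methylphenylsulfonyloxy)-2-(2,4,5-trimethoxyphenyl)prop-2-enoate | COC(=O)/C(=C\OS(=O)(=O)c1ccc(C)cc1)c1cc(OC)c(OC)cc1OC | intermediate
5 | 3,5-dimethoxyphenol | COc1cc(O)cc(OC)c1 | starting material
6 | methyl (Z)-3-(3,5-dimethoxyphenoxy)-2-(2,4,5-trimethoxyphenyl)prop-2-enoate | COC(=O)/C(=C\Oc1cc(OC)cc(OC)c1)c1cc(OC)c(OC)cc1OC | intermediate
7 | (Z)-3-(3,5-dimethoxyphenoxy)-2-(2,4,5-trimethoxyphenyl)prop-2-enoic acid | OC(=O)/C(=C\Oc1cc(OC)cc(OC)c1)c1cc(OC)c(OC)cc1OC | intermediate
8 | (Z)-3-(3,5-dimethoxyphenoxy)-2-(2,4,5-trimethoxyphenyl)prop-2-enoic trifluoroacetic anhydride | O=C(OC(=O)C(F)(F)F)/C(=C\Oc1cc(OC)cc(OC)c1)c1cc(OC)c(OC)cc1OC | intermediate (not isolated)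
9 | 5,7-dimethoxy-3-(2,4,5-trimethoxyphenyl)chromen-4-one | COc1cc(OC)c2c(c1)occ(-c1cc(OC)c(OC)cc1OC)c2=O | intermediate
10 | 5-(dichloroboranyloxy)-7-methoxy-3-(2,4,5-trimethoxyphenyl)chromen-4-one (boron chelated to the C4 carbonyl) | COc1cc(OB(Cl)Cl)c2c(c1)occ(-c1cc(OC)c(OC)cc1OC)c2=O | intermediate (not isolated)
11 | 5-hydroxy-7-methoxy-3-(2,4,5-trimethoxyphenyl)chromen-4-one | COc1cc(O)c2c(c1)occ(-c1cc(OC)c(OC)cc1OC)c2=O | intermediate
12 | allyl bromide (3-bromoprop-1-ene) | C=CCBr | starting material
13 | 7-methoxy-5-(prop-2-enyloxy)-3-(2,4,5-trimethoxyphenyl)chromen-4-one | C=CCOc1cc(OC)cc2occ(-c3cc(OC)c(OC)cc3OC)c(=O)c12 | intermediate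
14 | 7-methoxy-6-(prop-2-enyl)-3-(2,4,5-trimethoxyphenyl)-6H-chromene-4,5-dione (racemic at C6) | COC1=CC2=C(C(=O)C1CC=C)C(=O)C(=CO2)c1cc(OC)c(OC)cc1OC | intermediate (not isolated)
15 | 5-hydroxy-7-methoxy-6-(prop-2-enyl)-3-(2,4,5-trimethoxyphenyl)chromen-4-one | COc1cc(OC)c(-c2coc3cc(OC)c(CC=C)c(O)c3c2=O)cc1OC | intermediate
16 | potassium 5-hydroxy-7-methoxy-4-oxo-6-(prop-2-enyl)-3-(2,4,5-trimethoxyphenyl)chromen-8-yl sulfate | COc1cc(OC)c(-c2coc3c(OS(=O)(=O)[O-])c(OC)c(CC=C)c(O)c3c2=O)cc1OC.[K+] | intermediate (not isolated)
17 | 5,8-dihydroxy-7-methoxy-6-(prop-2-enyl)-3-(2,4,5-trimethoxyphenyl)chromen-4-one | COc1cc(OC)c(-c2coc3c(O)c(OC)c(CC=C)c(O)c3c2=O)cc1OC | intermediate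
18 | 2-methylbut-2-ene | CC=C(C)C | starting material
19 | 5,8-dihydroxy-7-methoxy-6-(3-methylbut-2-enyl)-3-(2,4,5-trimethoxyphenyl)chromen-4-one | COc1cc(OC)c(-c2coc3c(O)c(OC)c(CC=C(C)C)c(O)c3c2=O)cc1OC | target

**Count and risks**

Total steps: 10. Longest linear sequence: 10 steps (1 to 19); all other inputs are purchased.

Steps most likely to fail:

1. Step 9. Hydroxide may open the pyranone at C2 faster than persulfate substitutes at C8, or the phenolate may be consumed by radical over-oxidation, so that little aryl sulfate forms. The fallback sets out from 15 and returns at 17. Teuber oxidation with ON(SO3K)2 in KH2PO4-buffered aqueous acetone, without strong base, should take the phenol with its free para position to the quinone 7-methoxy-6-(prop-2-enyl)-3-(2,4,5-trimethoxyphenyl)chromene-4,5,8-trione F1. A reductive shake with aqueous Na2S2O4 and ethyl acetate should then give hydroquinone 17.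

2. Step 5. Trifluoroacetylation of the electron-rich rings, or acid-induced loss of the phenol from the vinyl ether, may compete with acylation at C4a. The fallback sets out from 1 and 5 and returns at 9 by the deoxybenzoin route. Saponification of 1 with LiOH should give (2,4,5-trimethoxyphenyl)acetic acid F2. Heating F2 with 5 in BF3·OEt2 should acylate the phenol ortho to its hydroxyl and give 1-(2-hydroxy-4,6-dimethoxyphenyl)-2-(2,4,5-trimethoxyphenyl)ethanone F3. Condensation of F3 with Me2NCH(OMe)2 in hot toluene should add C2 and close ring C to 9.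

3. Step 3. The phenoxide may attack sulfur (sulfonyl transfer to the phenol) instead of the β-carbon. The fallback sets out from 3 and returns at 6. (COCl)2 with catalytic DMF in CH2Cl2 at 0 °C should convert the enol into methyl (Z)-3-chloro-2-(2,4,5-trimethoxyphenyl)prop-2-enoate F4, a vinylic electrophile with a single reactive site. Phenol 5 with K2CO3 in DMF should then displace chloride by addition–elimination to give 6; the geometry of F4 is not critical because step 5 equilibrates the alkene.

Further compounds
F1 | step 9 | 7-methoxy-6-(prop-2-enyl)-3-(2,4,5-trimethoxyphenyl)chromene-4,5,8-trione | COC1=C(CC=C)C(=O)C2=C(OC=C(C2=O)c2cc(OC)c(OC)cc2OC)C1=O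
F2 | step 5 | (2,4,5-trimethoxyphenyl)acetic acid | OC(=O)Cc1cc(OC)c(OC)cc1OC
F3 | step 5 | 1-(2-hydroxy-4,6-dimethoxyphenyl)-2-(2,4,5-trimethoxyphenyl)ethanone | COc1cc(O)c(C(=O)Cc2cc(OC)c(OC)cc2OC)c(OC)c1
F4 | step 3 | methyl (Z)-3-chloro-2-(2,4,5-trimethoxyphenyl)prop-2-enoate | COC(=O)/C(=C\Cl)c1cc(OC)c(OC)cc1OC
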